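## Retrosynthetic overview

1. The benzene ring is bought as 2,3,6-trimethylphenol; the dihydropyran ring is the only ring made, and it is closed last, by the O1–C8a bond.
2. Key disconnection: C4–C4a and O1–C8a are made in one palladium/norbornene (Catellani-type) annulation between 4-iodo-2,3,6-trimethylphenyl pivalate (iodine on C8a) and a γ-bromo tertiary alcohol, BrCH2CH2–C2(CH3)(OH)–chain, that already carries all three stereocentres and the terminal alkene.
3. Enabling feature: in the benzene ring, C8a lies between C8 (methyl, blocked) and C4a (whose only substituent is the ring methylene C4), and O1 sits on the fully substituted C2, three atoms from C4a. The para-iodinated phenol therefore has exactly one ortho C–H and one ortho methyl, and the alkoxide has no hydrogen on its carbinol carbon.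
4. The bromo alcohol comes from an E-allylic alcohol by Sharpless epoxidation (sets C2), Red-Al opening and bromination; the allylic alcohol comes from a terminal alkyne by Negishi carboalumination.
5. The chain with C4' and C8' is assembled from (S)-citronellyl bromide, (S)-3-bromo-2-methylpropan-1-ol and 4-bromo-2-methylbut-1-ene by two copper-catalysed sp3–sp3 couplings, so the terminal alkene is present from step 1 and no hydrogenation is used anywhere.

Key step: step 13

Remark on the chemistry: tocopherol numbering is used (O1, C2, C3, C4, C4a, C5–C8, C8a; chain C1'–C13'); with the terminal alkene the CIP descriptors of the target are 2R,4'R,8'S, the spatial arrangement at all three centres being that of natural α-tocopherol, and enantiopure 1 and 6 are taken as purchased.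

## Route

Step 1
Reactants: 1 (S)-3-bromo-2-methylpropan-1-ol; 2 4-bromo-2-methylbut-1-ene
Product: 4 (R)-2,6-dimethylhept-6-en-1-ol, via 3-methylbut-3-enylmagnesium bromide 3 (not isolated)
Conditions: 2, Mg, THF; then 1, Li2CuCl4 (cat.), THF, −20 °C → rt (2.5 equiv of 3)
Reagents that add atoms: none
Why: Kochi-type Li2CuCl4-catalysed sp3–sp3 coupling of a primary bromide with a homoallylic Grignard reagent; the first equivalent of 3 only deprotonates the hydroxyl, and the stereocentre (future C8') is a spectator whose descriptor changes from S to R by priority alone.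

Step 2
Reactants: 4 (R)-2,6-dimethylhept-6-en-1-ol
Product: 5 (R)-7-bromo-2,6-dimethylhept-1-ene
Conditions: CBr4, PPh3, CH2Cl2, 0 °C
Reagents that add atoms: carbon tetrabromide, BrC(Br)(Br)Br
Why: Appel bromination of a primary alcohol under neutral conditions; the stereocentre is β to the reacting carbon and the alkene is inert.

Step 3
Reactants: 6 (S)-8-bromo-2,6-dimethyloct-2-ene ((S)-citronellyl bromide)
Product: 8 (S)-6-bromo-4-methylhexan-1-ol, via (S)-6-bromo-4-methylhexanal 7 (not isolated)
Conditions: O3, CH2Cl2/MeOH, −78 °C; then NaBH4, −78 → 0 °C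
Reagents that add atoms: ozone, [O-][O+]=O
Why: Ozonolysis of the only alkene of 6 with reductive NaBH4 work-up should give the primary alcohol at the future C1', leaving the primary bromide and the stereocentre (future C4') untouched.

Step 4
Reactants: 8 (S)-6-bromo-4-methylhexan-1-ol
Product: 9 (S)-1-bromo-6-chloro-3-methylhexane
Conditions: N-chlorosuccinimide, PPh3, CH2Cl2, 0 °C → rt
Reagents that add atoms: N-chlorosuccinimide, O=C1CCC(=O)N1Cl
Why: Appel-type chlorination turns the hydroxyl into a primary chloride that is far less reactive than the bromide at the other end, which differentiates the two termini for the next coupling.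

Step 5
Reactants: 5 (R)-7-bromo-2,6-dimethylhept-1-ene; 9 (S)-1-bromo-6-chloro-3-methylhexane
Product: 11 (6S,10R)-13-chloro-2,6,10-trimethyltridec-1-ene, via (R)-2,6-dimethylhept-6-enylmagnesium bromide 10 (not isolated)
Conditions: 5, Mg, THF; then 9, Li2CuCl4 (cat.), THF, −20 → 0 °C
Reagents that add atoms: none
Why: Kochi-type Li2CuCl4-catalysed coupling of Grignard reagent 10 with the primary bromide of 9 should be chemoselective for C–Br over C–Cl; both stereocentres are spectators and the C6'–C7' bond is made without touching the alkene.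

Step 6
Reactants: 11 (6S,10R)-13-chloro-2,6,10-trimethyltridec-1-ene
Product: 12 (6S,10R)-2,6,10-trimethylpentadec-1-en-14-yne
Conditions: LiC≡CH·H2NCH2CH2NH2, NaI (cat.), DMSO, rt → 40 °C
Reagents that add atoms: lithium acetylide (as its ethylenediamine complex), [Li]C#C
Why: SN2 alkylation of lithium acetylide by the primary chloride (iodide-catalysed) installs the terminal alkyne whose two carbons become C2 and C3.

Step 7
Reactants: 12 (6S,10R)-2,6,10-trimethylpentadec-1-en-14-yne
Product: 15 (2E,7R,11S)-3,7,11,15-tetramethylhexadeca-2,15-dien-1-ol, via alkenyldimethylalane 13 (not isolated), via lithium alkenylalanate 14 (not isolated)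
Conditions: Me3Al, Cp2ZrCl2 (cat.), CH2Cl2, 0 °C → rt; n-BuLi, THF/hexane, −78 °C; (CH2O)n, −78 °C → rt
Reagents that add atoms: trimethylaluminium, C[Al](C)C; formaldehyde (as paraformaldehyde), C=O
Why: Negishi zirconium-catalysed carboalumination adds CH3 and Al syn across the terminal alkyne (methyl to the internal carbon), and hydroxymethylation of the alanate proceeds with retention, which fixes the E geometry; the 1,1-disubstituted alkene is not carbometallated by Me3Al/Cp2ZrCl2.

Step 8
Reactants: 15 (2E,7R,11S)-3,7,11,15-tetramethylhexadeca-2,15-dien-1-ol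
Product: 16 [(2R,3R)-3-methyl-3-[(4R,8S)-4,8,12-trimethyltridec-12-en-1-yl]oxiran-2-yl]methanol
Conditions: Ti(OiPr)4 (cat.), D-(−)-diethyl tartrate (cat.), t-BuOOH, 4 Å molecular sieves, CH2Cl2, −20 °C
Reagents that add atoms: tert-butyl hydroperoxide, CC(C)(C)OO
Why: Sharpless asymmetric epoxidation of a geraniol-type E-allylic alcohol; the D-(−)-tartrate titanium complex delivers oxygen to the face that gives the (2R,3R)-epoxide, so the future C2 is set by reagent control, and the remote alkene has no directing hydroxyl and stays intact.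

Step 9
Reactants: 16 [(2R,3R)-3-methyl-3-[(4R,8S)-4,8,12-trimethyltridec-12-en-1-yl]oxiran-2-yl]methanol
Product: 17 (3R,7R,11S)-3,7,11,15-tetramethylhexadec-15-ene-1,3-diol
Conditions: NaAlH2(OCH2CH2OMe)2 (Red-Al), THF, 0 °C → rt
Reagents that add atoms: none
Why: Regioselective Red-Al opening of a 2,3-epoxy alcohol: hydride is delivered from the alkoxyaluminate to the oxirane CH carbon to give the 1,3-diol, and the C–O bond at the quaternary carbon is kept, so the tertiary carbinol retains the R configuration.

Step 10
Reactants: 17 (3R,7R,11S)-3,7,11,15-tetramethylhexadec-15-ene-1,3-diol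
Product: 18 (3R,7R,11S)-1-bromo-3,7,11,15-tetramethylhexadec-15-en-3-ol
Conditions: CBr4, PPh3, CH2Cl2, 0 °C
Reagents that add atoms: carbon tetrabromide, BrC(Br)(Br)Br
Why: Appel bromination should be selective for the primary hydroxyl, because the tertiary hydroxyl does not form a displaceable alkoxyphosphonium species at 0 °C.

Step 11
Reactants: 19 2,3,6-trimethylphenol
Product: 20 4-iodo-2,3,6-trimethylphenol
Conditions: N-iodosuccinimide, TsOH (cat.), MeCN, 0 °C → rt
Reagents that add atoms: N-iodosuccinimide, O=C1CCC(=O)N1I
Why: Electrophilic aromatic iodination at the only position para to the hydroxyl (the other free position is meta), which places iodine on the future C8a.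

Step 12
Reactants: 20 4-iodo-2,3,6-trimethylphenol
Product: 21 4-iodo-2,3,6-trimethylphenyl 2,2-dimethylpropanoate
Conditions: pivaloyl chloride, Et3N, DMAP (cat.), CH2Cl2, rt
Reagents that add atoms: pivaloyl chloride, CC(C)(C)C(=O)Cl
Why: DMAP-catalysed acylation of the hindered phenol; a pivalate between two ortho methyl groups should be inert to carbonate base and to palladium in the next step.

Step 13
Reactants: 21 4-iodo-2,3,6-trimethylphenyl 2,2-dimethylpropanoate; 18 (3R,7R,11S)-1-bromo-3,7,11,15-tetramethylhexadec-15-en-3-ol
Product: 22 (2R)-2,5,7,8-tetramethyl-2-[(4R,8S)-4,8,12-trimethyltridec-12-en-1-yl]-3,4-dihydro-2H-chromen-6-yl 2,2-dimethylpropanoate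
Conditions: Pd(OAc)2 (10 mol %), XPhos (20 mol %), norbornene (1.5 equiv), Cs2CO3, MeCN/toluene, 90 °C
Reagents that add atoms: none
Why: Proposed new method: a palladium/norbornene (Catellani-type) annulation in which zerovalent palladium inserts into the C8a–I bond of 21, norbornene inserts, the resulting alkylpalladium activates the only free ortho C–H (future C4a) to give an aryl–norbornyl palladacycle, the primary C–Br of 18 adds oxidatively to give tetravalent palladium, reductive elimination makes C4–C4a, norbornene is expelled by β-carbon elimination because the ipso carbon is now flanked by the C8 methyl and C4, and the tethered tertiary alkoxide binds divalent palladium and reductively eliminates to form O1–C8a. The closest known reactions are the palladium/norbornene ortho-alkylation/ipso-amination of aryl iodides with bromoalkylamines (indolines, tetrahydroquinolines), the analogous annulation with epoxides that ends in an aryl C–O reductive elimination (2,3-dihydrobenzofurans), and the palladium-catalysed intramolecular etherification of aryl halides by tertiary alcohols with bulky biarylphosphines (2,2-dialkylchromans); new here is their combination with a 3-bromoalkyl tertiary alcohol to close a six-membered ring. The dihydropyran ring is closed by C(aryl)–O reductive elimination from a seven-membered oxapalladacycle (Pd, C8a, C4a, C4, C3, C2, O1), which delivers the six-membered ring. No stereocentre is created: C2 keeps its R configuration because its C–O bond is never broken, only O–H and later O–Pd. The step needs ortho alkylation before ipso termination and alkylation at one site only; the substrate secures this through its single ortho hydrogen, the C8 methyl that allows norbornene extrusion only after alkylation, and a carbinol carbon without hydrogen that rules out β-hydride loss from the palladium alkoxide, while the unactivated 1,1-disubstituted alkene should not compete with strained norbornene for arylpalladium.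

Step 14
Reactants: 22 (2R)-2,5,7,8-tetramethyl-2-[(4R,8S)-4,8,12-trimethyltridec-12-en-1-yl]-3,4-dihydro-2H-chromen-6-yl 2,2-dimethylpropanoate
Product: 23 (2R)-2,5,7,8-tetramethyl-2-[(4R,8S)-4,8,12-trimethyltridec-12-en-1-yl]-3,4-dihydro-2H-chromen-6-ol
Conditions: LiAlH4, THF, 0 °C → rt, under argon
Reagents that add atoms: none
Why: Reductive cleavage of the aryl pivalate by hydride releases the phenol without acid, so the 1,1-disubstituted alkene should neither migrate nor add solvent, and the aryl ether and the three stereocentres are inert.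

## Compound list

1 | (S)-3-bromo-2-methylpropan-1-ol | BrC[C@@H](C)CO | starting material
2 | 4-bromo-2-methylbut-1-ene | C=C(C)CCBr | starting material
3 | 3-methylbut-3-enylmagnesium bromide | C=C(C)CC[Mg]Br | intermediate
4 | (R)-2,6-dimethylhept-6-en-1-ol | C=C(C)CCC[C@@H](C)CO | intermediate
5 | (R)-7-bromo-2,6-dimethylhept-1-ene | C=C(C)CCC[C@@H](C)CBr | intermediate
6 | (S)-8-bromo-2,6-dimethyloct-2-ene ((S)-citronellyl bromide) | BrCC[C@@H](C)CCC=C(C)C | starting material
7 | (S)-6-bromo-4-methylhexanal | BrCC[C@@H](C)CCC=O | intermediate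
8 | (S)-6-bromo-4-methylhexan-1-ol | BrCC[C@@H](C)CCCO | intermediate
9 | (S)-1-bromo-6-chloro-3-methylhexane | BrCC[C@@H](C)CCCCl | intermediate
10 | (R)-2,6-dimethylhept-6-enylmagnesium bromide | C=C(C)CCC[C@@H](C)C[Mg]Br | intermediate
11 | (6S,10R)-13-chloro-2,6,10-trimethyltridec-1-ene | C=C(C)CCC[C@@H](C)CCC[C@@H](C)CCCCl | intermediate
12 | (6S,10R)-2,6,10-trimethylpentadec-1-en-14-yne | C=C(C)CCC[C@@H](C)CCC[C@@H](C)CCCC#C | intermediate
13 | dimethyl[(1E,6R,10S)-2,6,10,14-tetramethylpentadeca-1,14-dien-1-yl]alane | C=C(C)CCC[C@@H](C)CCC[C@@H](C)CCC/C(C)=C/[Al](C)C | intermediate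
14 | lithium butyl(dimethyl)[(1E,6R,10S)-2,6,10,14-tetramethylpentadeca-1,14-dien-1-yl]alanate | [Li+].C=C(C)CCC[C@@H](C)CCC[C@@H](C)CCC/C(C)=C/[Al-](C)(C)CCCC | intermediate
15 | (2E,7R,11S)-3,7,11,15-tetramethylhexadeca-2,15-dien-1-ol | C=C(C)CCC[C@@H](C)CCC[C@@H](C)CCC/C(C)=C/CO | intermediate
16 | [(2R,3R)-3-methyl-3-[(4R,8S)-4,8,12-trimethyltridec-12-en-1-yl]oxiran-2-yl]methanol | C=C(C)CCC[C@@H](C)CCC[C@@H](C)CCC[C@@]1(C)O[C@@H]1CO | intermediate
17 | (3R,7R,11S)-3,7,11,15-tetramethylhexadec-15-ene-1,3-diol | C=C(C)CCC[C@@H](C)CCC[C@@H](C)CCC[C@](O)(C)CCO | intermediate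
18 | (3R,7R,11S)-1-bromo-3,7,11,15-tetramethylhexadec-15-en-3-ol | C=C(C)CCC[C@@H](C)CCC[C@@H](C)CCC[C@](O)(C)CCBr | intermediate
19 | 2,3,6-trimethylphenol | Cc1ccc(C)c(C)c1O | starting material
20 | 4-iodo-2,3,6-trimethylphenol | Cc1cc(I)c(C)c(C)c1O | intermediate
21 | 4-iodo-2,3,6-trimethylphenyl 2,2-dimethylpropanoate | Cc1cc(I)c(C)c(C)c1OC(=O)C(C)(C)C | intermediate
22 | (2R)-2,5,7,8-tetramethyl-2-[(4R,8S)-4,8,12-trimethyltridec-12-en-1-yl]-3,4-dihydro-2H-chromen-6-yl 2,2-dimethylpropanoate | C=C(C)CCC[C@@H](C)CCC[C@@H](C)CCC[C@]1(C)CCc2c(C)c(OC(=O)C(C)(C)C)c(C)c(C)c2O1 | intermediate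
23 | (2R)-2,5,7,8-tetramethyl-2-[(4R,8S)-4,8,12-trimethyltridec-12-en-1-yl]-3,4-dihydro-2H-chromen-6-ol | C=C(C)CCC[C@@H](C)CCC[C@@H](C)CCC[C@]1(C)CCc2c(C)c(O)c(C)c(C)c2O1 | target

## Step count and risks

Total step count: 14. Longest linear sequence: 10 steps (steps 1, 2, 5, 6, 7, 8, 9, 10, 13, 14).

Steps most likely to fail:

1. Step 13 (proposed new method).
   - What may go wrong: palladation of the crowded C–H between the C5 methyl and the palladium-bearing carbon may be slow, so that ipso termination or proto-dehalogenation occurs before alkylation. Base may cyclise 18 to an oxetane faster than it is consumed. The final C–O reductive elimination to an electron-rich, hexasubstituted arene may stall.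
   - Fallback, from 18, rejoining at 23 (known chemistry only): purchased 1-bromo-2,5-dimethoxy-3,4,6-trimethylbenzene is converted with Mg in THF into (2,5-dimethoxy-3,4,6-trimethylphenyl)magnesium bromide F1. Two equivalents of F1 are coupled with 18 under Li2CuCl4 catalysis (the first equivalent deprotonates the tertiary hydroxyl) to give (3R,7R,11S)-1-(2,5-dimethoxy-3,4,6-trimethylphenyl)-3,7,11,15-tetramethylhexadec-15-en-3-ol F2. Oxidative demethylation with (NH4)2Ce(NO3)6 in MeCN/H2O at 0 °C gives the hydroxyalkyl quinone 2-[(3R,7R,11S)-3-hydroxy-3,7,11,15-tetramethylhexadec-15-en-1-yl]-3,5,6-trimethylcyclohexa-2,5-diene-1,4-dione F3. MeOH with catalytic TsOH and 3 Å molecular sieves closes the cyclic methyl ketal (2R)-8a-methoxy-2,5,7,8-tetramethyl-2-[(4R,8S)-4,8,12-trimethyltridec-12-en-1-yl]-2,3,4,8a-tetrahydro-6H-chromen-6-one F4 by attack of the tertiary hydroxyl on the quinone carbonyl carbon; this is the same O1–C8a bond, and the C2–O bond is untouched. Ascorbic acid in aqueous THF reduces F4 to 23 with loss of methanol. Compounds 20, 21 and 22 are then not needed.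

2. Step 10.
   - What may go wrong: during phosphonium activation the tertiary hydroxyl may attack intramolecularly (oxetane formation), or the tertiary alcohol may ionise and eliminate.
   - Fallback, from 17, rejoining at 18: TsCl in pyridine at 0 °C should sulfonylate only the primary hydroxyl to give (3R,7R,11S)-3-hydroxy-3,7,11,15-tetramethylhexadec-15-en-1-yl 4-methylbenzenesulfonate F5, which is isolated. LiBr in acetone then displaces the sulfonate to give 18. This separates activation from substitution and avoids phosphonium intermediates.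

3. Step 5.
   - What may go wrong: Wurtz-type homocoupling, halogen–magnesium exchange between 10 and 9, or slow coupling of the β-branched Grignard reagent may erode the yield of the joined chain.
   - Fallback, from 5 and 9, rejoining at 11: 5 and PhSO2Na in DMF give {[(2R)-2,6-dimethylhept-6-en-1-yl]sulfonyl}benzene F6. n-BuLi in THF at −78 °C gives the α-lithio sulfone F7, which is alkylated at the bromide terminus of 9 to give 13-chloro-2,6,10-trimethyl-7-(phenylsulfonyl)tridec-1-ene F8 (6R,10R by CIP; mixture at C7, which is of no consequence). Mg in MeOH removes the sulfonyl group and returns 11. The same C6'–C7' bond is made by carbanion alkylation instead of copper catalysis.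

Further compounds

F1 | step 13 | (2,5-dimethoxy-3,4,6-trimethylphenyl)magnesium bromide | COc1c(C)c(C)c(OC)c(C)c1[Mg]Br
F2 | step 13 | (3R,7R,11S)-1-(2,5-dimethoxy-3,4,6-trimethylphenyl)-3,7,11,15-tetramethylhexadec-15-en-3-ol | C=C(C)CCC[C@@H](C)CCC[C@@H](C)CCC[C@](O)(C)CCc1c(C)c(OC)c(C)c(C)c1OC
F3 | step 13 | 2-[(3R,7R,11S)-3-hydroxy-3,7,11,15-tetramethylhexadec-15-en-1-yl]-3,5,6-trimethylcyclohexa-2,5-diene-1,4-dione | C=C(C)CCC[C@@H](C)CCC[C@@H](C)CCC[C@](O)(C)CCC1=C(C)C(=O)C(C)=C(C)C1=O
F4 | step 13 | (2R)-8a-methoxy-2,5,7,8-tetramethyl-2-[(4R,8S)-4,8,12-trimethyltridec-12-en-1-yl]-2,3,4,8a-tetrahydro-6H-chromen-6-one | C=C(C)CCC[C@@H](C)CCC[C@@H](C)CCC[C@]1(C)CCC2=C(C)C(=O)C(C)=C(C)C2(OC)O1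
F5 | step 10 | (3R,7R,11S)-3-hydroxy-3,7,11,15-tetramethylhexadec-15-en-1-yl 4-methylbenzenesulfonate | C=C(C)CCC[C@@H](C)CCC[C@@H](C)CCC[C@](O)(C)CCOS(=O)(=O)c1ccc(C)cc1
F6 | step 5 | {[(2R)-2,6-dimethylhept-6-en-1-yl]sulfonyl}benzene | C=C(C)CCC[C@@H](C)CS(=O)(=O)c1ccccc1
F7 | step 5 | [(2R)-2,6-dimethyl-1-(phenylsulfonyl)hept-6-en-1-yl]lithium | C=C(C)CCC[C@@H](C)C([Li])S(=O)(=O)c1ccccc1
F8 | step 5 | 13-chloro-2,6,10-trimethyl-7-(phenylsulfonyl)tridec-1-ene | C=C(C)CCC[C@@H](C)C(CC[C@@H](C)CCCCl)S(=O)(=O)c1ccccc1
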